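# The target by desymmetrising C–H oxygenation of a symmetric diaryl ether

## Structural features

1. The target 10 (C30H26O8) holds four benzene rings and no other ring. Two central rings, A (1,4-disubstituted) and B (1,3,4-trisubstituted), are joined through one ether oxygen (C4'–O–C4), and rings C and D are terminal 2,4-dihydroxyphenyl rings.
2. Para to the ether oxygen, C1' of ring A and C1 of ring B each carry the same CH2–CH2–C(=O) chain. Its carbonyl carbon is bound to C1 of ring C or D and is hydrogen-bonded to the 2-OH there.
3. There is no stereocentre, no stereogenic double bond and no hindered axis, so no stereocentres stand next to each other and the compound is achiral.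
4. The only atom that breaks the twofold symmetry is the hydroxyl oxygen on C3 of ring B, ortho to the ether oxygen and meta to the chain. This is the 4-aryloxy-3-hydroxy pattern, not the 3-aryloxy-4-hydroxy pattern that an ortho C–O coupling of two 4-hydroxyphenyl monomers would leave.
5. Fragile groups are the five free phenols (air-sensitive as phenolates, ring B being a catechol monoether) and the two enolisable ketones. Above all, rings C and D would outrun rings A and B towards any electrophile or oxidant.
6. The real difficulty has three parts: the unsymmetrical ether between two electron-rich, unactivated rings, the choice between the two neighbouring oxygens of ring B, and doing both without protecting five phenols.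
7. The key step exploits the hidden symmetry of the A–O–B core. Once the oxygen on C3 is removed, C3–H and C5–H of ring B and C3'–H and C5'–H of ring A are four equivalent positions. They are the most electron-rich open positions of a bis(4-alkylphenyl) ether, and oxygenation of any one of them gives exactly the pattern of ring B.

## Logic of the disconnections

**10 ⇒ 7 + two 8 (through 9).**
- Bonds cut: the two C(=O)–C1 bonds to rings C and D.
- Reason: rings C and D are the most nucleophilic and most oxidisable parts of 10. If they arrive last, no earlier step has to spare or protect them. The innate reactivity of 8 at its C4 already writes the 2,4-dihydroxy pattern, and each ketone is carried up to this point as an inert nitrile.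
- Gain: a C30 pentaphenol becomes a C18 monophenol plus a commodity arene, and all protecting groups vanish.
- Demand: an electrophile weak enough to attack only the doubly activated ring of 8, reaction at both ends, and tolerance of the free C3–OH.

**7 ⇒ 3 + 5 (through 6), the key disconnection.**
- Bond cut: C3–O(H) on ring B, and not the ether bond.
- Reason: removal of this one oxygen turns the unsymmetrical core into the C2v-symmetric 3, whose ether bond no longer has to be made at all. The question "which oxygen of the catechol carries the aryl group" disappears, because the four positions ortho to the ether oxygen are equivalent.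
- In one sentence, the route is a single C–H oxygenation of the symmetric diaryl ether 3 at one of its four equivalent positions ortho to the ether oxygen. That sentence does not fit the ether-coupling/aldol route.
- Gain: half as many distinct carbons, and a precursor open to two-directional synthesis.
- Demand: attack on the ring and not on benzylic C–H, ortho to oxygen and not ortho to the chain, and a stop after one oxygen.

**3 ⇒ 1 + two 2.**
- Bonds cut: C1–CH2 and C1'–CH2.
- Reason: this is the only cut that leads back to a bulk diaryl ether with both para positions already marked. The three-carbon arm comes complete and in the right oxidation state, so no alkene reduction follows.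
- Gain: all C18 of 3 in one operation from two purchased materials.
- Demand: an sp2–sp3 coupling that tolerates a nitrile, outruns β-hydride elimination and goes to completion at both bromides.

**5 ⇒ 4.**
- Bonds cut: the two acyl C–O bonds of the cyclic peroxide.
- Reason: 5 is not an article of commerce, but it is one step from a bulk diacid chloride and a solid peroxide source.
- Gain: a one-step side branch.
- Demand: mild, anhydrous handling of an energetic compound.

## Other disconnections considered

**Alternative 1:** This is the first that comes to mind.
- Cut: the ether bond C4–O, and the two Cα–Cβ bonds of the chains.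
- Forward key step: an SNAr or Ullmann-type O-arylation joins the two benzaldehyde halves. One is a phenol whose neighbouring oxygen is masked as a methyl ether, the other a 4-halo partner. The product is 4-(4-formylphenoxy)-3-methoxybenzaldehyde A1.
- Continuation: a twofold Claisen–Schmidt condensation with a doubly O-benzylated acetophenone partner would give the bis-chalcone A2. Hydrogenation with hydrogenolysis would give the 3-O-methyl ether A3, and a last O-demethylation would give 10.
- Ground for preferring the chosen plan: the sequence is sound, but it carries five O-protecting groups on and off. It pays for the O3/O4 differentiation with a methyl ether that must be cleaved by a hard Lewis acid at the very end, next to a diaryl ether and several other Lewis-basic oxygens. Each C–C bond it forms needs a reduction afterwards. It would run to about twice the length of the chosen plan, which needs no protecting group and no redox correction.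

**Alternative 2:**
- Cut: the same ether bond, in the biomimetic sense.
- Forward key step: an anodic or hypervalent-iodine C–O phenol coupling of two molecules of davidigenin A4.
- Ground for preferring the chosen plan: a phenoxyl radical or phenoxenium ion carries spin or charge on the carbons ortho and para to its own oxygen. Para is blocked by the chain, so the second phenol oxygen bonds to C3 while the acceptor ring keeps its OH at C4. That leads to the 3-aryloxy-4-hydroxy isomer A5, a constitutional isomer of 10.
- To reach 10, the acceptor would have to be the 3-hydroxyphenyl monomer A6 and be attacked at C4, although its C6 (para to the OH, unhindered) is the intrinsically preferred site. It would also be a cross-coupling of two phenols of similar oxidation potential in the presence of more easily oxidised resorcinol rings. Structure and mechanism both speak against it.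

**Alternative 3:**
- Cut: both aryl–CH2 bonds first, keeping the C3 oxygen and starting from purchased 2-phenoxyphenol A7.
- Forward key step: after sulfonylation to 2-phenoxyphenyl methanesulfonate A8, a twofold para-bromination gives 5-bromo-2-(4-bromophenoxy)phenyl methanesulfonate A9. A twofold coupling with 2 and loss of the sulfonate would then give 7.
- Ground for preferring the chosen plan: the position on ring B must be decided by a contest between two oxygen substituents on the less reactive ring. Once ring A is para-brominated, its ortho positions and the position para to the sulfonate compete with the wanted one. A masking and an unmasking step are added. In the chosen plan the same regiochemical question is answered by symmetry and not by a rate difference.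

Key step: step 3

Assumption: the target SMILES contains no stereogenic element, so "single enantiomer" calls for no stereocontrol, and the route aims at the constitution exactly as written (ether oxygen para to both chains, OH on C3 of ring B).

## Route

**Step 1**
Reactants: 1 bis(4-bromophenyl) ether; 2 2-cyanoethylzinc bromide (commercial 0.5 M solution in THF)
Product: 3 3,3'-(oxydi-4,1-phenylene)dipropanenitrile
Conditions: 2 (2.6 equiv), Pd(OAc)2 (2 mol %), SPhos (4 mol %), THF, 50 °C
Reagents that add atoms: none
Why: Twofold Negishi sp2–sp3 coupling; the functionalised primary alkylzinc halide tolerates its own nitrile, and the bulky biarylphosphine should make reductive elimination faster than β-hydride elimination. An excess of 2 should drive both equivalent C–Br bonds to react, and no stereocentre is formed.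

**Step 2**
Reactants: 4 phthaloyl dichloride
Product: 5 phthaloyl peroxide (2,3-benzodioxine-1,4-dione)
Conditions: 2Na2CO3·3H2O2 (excess), CH2Cl2, 23 °C; filter, concentrate below 30 °C, use at once
Reagents that add atoms: sodium percarbonate, [Na+].[Na+].[Na+].[Na+].[O-]C([O-])=O.[O-]C([O-])=O.OO.OO.OO
Why: Double acyl substitution of the diacid chloride by the hydrogen peroxide held in the solid percarbonate closes the six-membered cyclic diacyl peroxide, while the carbonate takes up HCl. This is the standard type of preparation of cyclic diacyl peroxides; 5 is energetic and should be made in small batches behind a shield.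

**Step 3**
Reactants: 3 3,3'-(oxydi-4,1-phenylene)dipropanenitrile; 5 phthaloyl peroxide
Product: 7 3-[4-[4-(2-cyanoethyl)phenoxy]-3-hydroxyphenyl]propanenitrile, via aryl hydrogen phthalate 6 (not isolated)
Conditions: 5 (0.9 equiv), (CF3)2CHOH, 23→40 °C; evaporate; then sat. aq NaHCO3, THF, 40 °C, N2; recover unreacted 3
Reagents that add atoms: none
Why: Arene C–H hydroxylation with a cyclic diacyl peroxide (reverse-rebound aromatic oxygenation), a known reaction type for alkylarenes and aryl ethers. Homolysis of the O–O bond of 5 gives a tethered bis(acyloxyl) diradical; one electrophilic oxygen radical adds to the ring to give a cyclohexadienyl radical, and the second, held next to it by the phthaloyl tether, takes the hydrogen from the new sp3 carbon and rearomatises the ring to 6. Because the hydrogen abstraction follows the addition inside one species and no free chain carrier arises, the weaker benzylic and α-cyano C–H bonds should stay untouched. No ring is closed and no stereocentre is formed. Site selectivity: addition ortho to the ether oxygen places spin on the oxygen-bearing carbon and meets the largest HOMO coefficient, the para carbon is blocked by the chain and cannot lose hydrogen, and the positions ortho to the chain are activated only by alkyl. Since C3, C5, C3' and C5' of 3 are equivalent by symmetry, every such addition leads to one constitution, the 4-aryloxy-3-hydroxy pattern of ring B. Mono-selectivity should come from three sources: the acyloxy group of 6 weakens the donor power of the shared ether oxygen for both rings, only two instead of four good sites are left, and 5 is the limiting reagent. Bicarbonate then cleaves the aryl ester through its neighbouring carboxylate (by way of phthalic anhydride) under conditions that leave the nitriles alone, and neutral 7 is extracted while phthalate stays in the water.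

**Step 4**
Reactants: 7 3-[4-[4-(2-cyanoethyl)phenoxy]-3-hydroxyphenyl]propanenitrile; 8 resorcinol
Product: 10 target, via bis(ketiminium chloride) 9 (not isolated)
Conditions: 8 (5 equiv), ZnCl2 (fused), HCl (g), Et2O–dioxane, 0→23 °C; decant; then H2O, 100 °C
Reagents that add atoms: water, O; hydrogen chloride, Cl (its chloride stays only in intermediate 9)
Why: Twofold Houben–Hoesch acylation; the nitrilium-type electrophile made from nitrile, HCl and ZnCl2 is weak enough to attack only C4 of 8 (para to one OH, ortho to the other), which writes the 2,4-dihydroxyphenyl ketone pattern, while rings A and B as monooxygen-activated rings should not react. Hot water hydrolyses 9 to the two ketones, and the excess of 8 should suppress double acylation of one resorcinol ring and O-imidoylation of the C3–OH.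

## Compound list

1 | bis(4-bromophenyl) ether | Brc1ccc(Oc2ccc(Br)cc2)cc1 | starting material
2 | 2-cyanoethylzinc bromide | N#CCC[Zn]Br | starting material
3 | 3,3'-(oxydi-4,1-phenylene)dipropanenitrile | N#CCCc1ccc(Oc2ccc(CCC#N)cc2)cc1 | intermediate
4 | phthaloyl dichloride | O=C(Cl)c1ccccc1C(=O)Cl | starting material
5 | phthaloyl peroxide (2,3-benzodioxine-1,4-dione) | O=C1OOC(=O)c2ccccc12 | intermediate
6 | 2-{[5-(2-cyanoethyl)-2-[4-(2-cyanoethyl)phenoxy]phenoxy]carbonyl}benzoic acid (aryl hydrogen phthalate) | N#CCCc1ccc(Oc2ccc(CCC#N)cc2OC(=O)c2ccccc2C(=O)O)cc1 | intermediate
7 | 3-[4-[4-(2-cyanoethyl)phenoxy]-3-hydroxyphenyl]propanenitrile | N#CCCc1ccc(Oc2ccc(CCC#N)cc2O)cc1 | intermediate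
8 | resorcinol | Oc1cccc(O)c1 | starting material
9 | bis(ketiminium chloride) of 10 (both C=O replaced by C=NH2+ Cl−) | [Cl-].[Cl-].[NH2+]=C(CCc1ccc(Oc2ccc(CCC(=[NH2+])c3ccc(O)cc3O)cc2O)cc1)c1ccc(O)cc1O | intermediate
10 | 1-(2,4-dihydroxyphenyl)-3-[4-[4-[3-(2,4-dihydroxyphenyl)-3-oxopropyl]-2-hydroxyphenoxy]phenyl]propan-1-one (achiral) | O=C(CCc1ccc(Oc2ccc(CCC(=O)c3ccc(O)cc3O)cc2O)cc1)c1ccc(O)cc1O | target

## Step count and least certain steps

Total step count: 4. Longest linear sequence: 3 (steps 1, 3 and 4). Step 2 is a one-step side branch that supplies the oxidant.

**Step 3 (key step).**
- Three processes are most likely to hurt. The first is a second oxygenation on the still unsubstituted ring, because the deactivation passed through the ether oxygen is only moderate. The second is addition of the oxygen radical at the blocked para carbon, followed by recombination, which dearomatises the ring. The third is slow conversion, because each ring receives only half of the donor power of the one oxygen.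
- The fallback replaces radical oxygen transfer by polar halogenation and cross-coupling. It sets out from 3 and returns at 7.
- Monobromination ortho to the ether oxygen (NBS, MeCN, dark, 0 °C) should give 3-[3-bromo-4-[4-(2-cyanoethyl)phenoxy]phenyl]propanenitrile F1.
- Miyaura borylation (B2pin2, KOAc, Pd(dppf)Cl2, dioxane, 80 °C) should give 3-[4-[4-(2-cyanoethyl)phenoxy]-3-(4,4,5,5-tetramethyl-1,3,2-dioxaborolan-2-yl)phenyl]propanenitrile F2.
- Oxone in aqueous acetone should then oxidise the C–B bond to the phenol 7. It avoids alkaline peroxide, which could hydrate the nitriles.
- The symmetry argument holds unchanged, and bromine deactivates its own ring more strongly.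

**Step 4.**
- The reaction may stall after the first addition, because the mono-ketiminium salt can separate from the ethereal medium before the second nitrile has reacted.
- Pinner-type O-imidoylation of the C3–OH or of 8 may divert nitrile into esters on hydrolysis.
- The fallback changes the electrophile from nitrilium to acyl. It sets out from 7 and returns at 10.
- Acid hydrolysis (6 M HCl, AcOH, reflux) should give 3-[4-[4-(2-carboxyethyl)phenoxy]-3-hydroxyphenyl]propanoic acid F3.
- F3 is heated with an excess of 8 in BF3·OEt2 (85 °C), a Nencki-type Friedel–Crafts/Fries acylation, and this is followed by an aqueous work-up.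
- In that variant, ring closure of the ring B arm onto the position para to the C3–OH is the process to watch. The large excess of the far more nucleophilic 8 is the safeguard.

**Step 1.**
- β-Hydride elimination from the aryl–Pd–CH2CH2CN intermediate would cause hydrodebromination.
- Incomplete reaction of the second bromide is possible, because the internally coordinated zinc reagent transmetalates slowly.
- The fallback builds the arm by alkene insertion instead of alkyl transfer. It sets out from 1 and returns at 3.
- A twofold Mizoroki–Heck reaction with acrylonitrile (Pd(OAc)2, P(o-tol)3, Et3N, DMF, 110 °C) should give (2E,2'E)-3,3'-(oxydi-4,1-phenylene)bis(prop-2-enenitrile) F4. Its alkene geometry is of no consequence.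
- Hydrogenation (H2 1 atm, Pd/C, EtOAc, 23 °C) should saturate both alkenes to 3 and leave the nitriles intact.

## Further compounds

F1 | step 3 | 3-[3-bromo-4-[4-(2-cyanoethyl)phenoxy]phenyl]propanenitrile | N#CCCc1ccc(Oc2ccc(CCC#N)cc2Br)cc1
F2 | step 3 | 3-[4-[4-(2-cyanoethyl)phenoxy]-3-(4,4,5,5-tetramethyl-1,3,2-dioxaborolan-2-yl)phenyl]propanenitrile | N#CCCc1ccc(Oc2ccc(CCC#N)cc2B2OC(C)(C)C(C)(C)O2)cc1
F3 | step 4 | 3-[4-[4-(2-carboxyethyl)phenoxy]-3-hydroxyphenyl]propanoic acid | O=C(O)CCc1ccc(Oc2ccc(CCC(=O)O)cc2O)cc1
F4 | step 1 | (2E,2'E)-3,3'-(oxydi-4,1-phenylene)bis(prop-2-enenitrile) | N#C/C=C/c1ccc(Oc2ccc(/C=C/C#N)cc2)cc1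
A1 | alternative 1 | 4-(4-formylphenoxy)-3-methoxybenzaldehyde | COc1cc(C=O)ccc1Oc1ccc(C=O)cc1
A2 | alternative 1 | tetra-O-benzyl 3-O-methyl bis-chalcone, (E,E) | COc1cc(/C=C/C(=O)c2ccc(OCc3ccccc3)cc2OCc2ccccc2)ccc1Oc1ccc(/C=C/C(=O)c2ccc(OCc3ccccc3)cc2OCc2ccccc2)cc1
A3 | alternative 1 | 3-O-methyl ether of the target | COc1cc(CCC(=O)c2ccc(O)cc2O)ccc1Oc1ccc(CCC(=O)c2ccc(O)cc2O)cc1
A4 | alternative 2 | davidigenin, 1-(2,4-dihydroxyphenyl)-3-(4-hydroxyphenyl)propan-1-one | O=C(CCc1ccc(O)cc1)c1ccc(O)cc1O
A5 | alternative 2 | 3-aryloxy-4-hydroxy constitutional isomer of the target | O=C(CCc1ccc(Oc2cc(CCC(=O)c3ccc(O)cc3O)ccc2O)cc1)c1ccc(O)cc1O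
A6 | alternative 2 | 1-(2,4-dihydroxyphenyl)-3-(3-hydroxyphenyl)propan-1-one | O=C(CCc1cccc(O)c1)c1ccc(O)cc1O
A7 | alternative 3 | 2-phenoxyphenol | Oc1ccccc1Oc1ccccc1
A8 | alternative 3 | 2-phenoxyphenyl methanesulfonate | CS(=O)(=O)Oc1ccccc1Oc1ccccc1
A9 | alternative 3 | 5-bromo-2-(4-bromophenoxy)phenyl methanesulfonate | CS(=O)(=O)Oc1cc(Br)ccc1Oc1ccc(Br)cc1
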